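A direct plan would make the allyl 5-arylpent-2-ynoate A1 by alkylating a propiolate dianion, build ring A by an Alder–Rickert cycloaddition of A1 with the silyloxydiene A2 (loss of ethene) to give the resorcylate A3, and then C-prenylate the phenoxide of A3 twice before unmasking. Its weakest steps would be:
- the acetylide alkylation leading to A1, because a strongly basic dianion and a 2-arylethyl halide would favour E2 elimination to the styrene;
- the double ortho C-prenylation of the phenoxide of A3, because O- competes with C-alkylation and mono/bis mixtures would form;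
- the thermal cycloaddition with ethene extrusion, because it would need about 185 °C and the diene A2 is hydrolytically fragile.

The route rests on building ring A from two open-chain partners that already carry all six substituents: methoxyalkyne 18 (OMe, one prenyl) and the vinylketene 19 released from diazo ketoester 15 (ester, arylethyl chain, second prenyl). A Danheiser-type benzannulation (Wolff rearrangement, [2+2] cycloaddition, 4π ring opening, 6π ring closure) forms C4–C5, C6–C1 and C3–C4 (C1 = carboxyl-bearing carbon, C4 = C–OH) and exploits the resorcinol monoether pattern whose free OH is flanked by two prenyl-bearing carbons. Hexasubstitution, the hindered ester and both C-prenyl groups are thus settled in one operation; phenoxide prenylation, acetylide alkylation and the high-temperature cycloaddition have no counterpart.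

Key step: step 8

Step 1
Reactants: 1 4-(2-bromoethyl)phenol
Product: 2 [4-(2-bromoethyl)phenoxy]tri(propan-2-yl)silane
Conditions: TIPSCl (1.1 eq), imidazole (2 eq), DMF, 0 °C to rt
Reagents that add atoms: chlorotri(propan-2-yl)silane (TIPSCl), CC(C)[Si](Cl)(C(C)C)C(C)C
Why: Imidazole-promoted O-silylation of the phenol (silyl ether formation) should proceed cleanly because the weak base does not ionise the phenol enough to displace the primary bromide, and the bulky triisopropylsilyl ether then survives the Grignard, DBU and ketene steps.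

Step 2
Reactants: 3 prop-2-yn-1-ol; 4 1-bromo-3-methylbut-2-ene (prenyl bromide)
Product: 5 6-methylhept-5-en-2-yn-1-ol
Conditions: CuI (10 mol%), Bu4NI (10 mol%), K2CO3 (1.5 eq), DMF, rt
Reagents that add atoms: none
Why: Copper-catalysed coupling of the terminal alkyne with the allylic bromide (SN2 alkylation of a copper acetylide) should give the skipped enyne, attack at the unhindered CH2 end of the prenyl unit being favoured over SN2′ attack at the tertiary carbon, and no stereocentre is formed.

Step 3
Reactants: 2 [4-(2-bromoethyl)phenoxy]tri(propan-2-yl)silane; 5 6-methylhept-5-en-2-yn-1-ol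
Product: 8 (2E)-6-methyl-2-{2-[4-(triisopropylsilyloxy)phenyl]ethyl}hepta-2,5-dien-1-ol, via 2-arylethylmagnesium bromide 6 (not isolated), via chelated alkenylmagnesium alkoxide 7 (not isolated)
Conditions: 2 (2.2 eq), Mg, THF, rt to 40 °C; separately 5 (1.0 eq), i-PrMgCl (1.0 eq), THF, 0 °C; combine, CuI (15 mol%), THF, rt to 45 °C; aq. NH4Cl, 0 °C
Reagents that add atoms: none
Why: Copper-catalysed anti-carbomagnesiation of a propargylic magnesium alkoxide places the arylethyl group on C2 and magnesium on C3 within a five-membered chelate, so protonation puts H cis to CH2OH and sets the (2E) trisubstituted alkene that later keeps the prenyl CH2 trans to the acyl group.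

Step 4
Reactants: 8 (2E)-6-methyl-2-{2-[4-(triisopropylsilyloxy)phenyl]ethyl}hepta-2,5-dien-1-ol
Product: 9 (2E)-6-methyl-2-{2-[4-(triisopropylsilyloxy)phenyl]ethyl}hepta-2,5-dienal
Conditions: activated MnO2 (15 eq), CH2Cl2, rt, dark
Reagents that add atoms: none
Why: Heterogeneous MnO2 oxidation of an allylic alcohol to the enal is neutral and chemoselective, so the (2E) geometry, the skipped 2,5-diene and the aryl silyl ether should be untouched.

Step 5
Reactants: 10 2-(trimethylsilyl)ethanol; 11 bromoacetyl bromide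
Product: 13 2-(trimethylsilyl)ethyl diazoacetate, via 2-(trimethylsilyl)ethyl bromoacetate 12 (not isolated)
Conditions: 11 (1.5 eq), NaHCO3 (3 eq), MeCN, 0 °C; aqueous wash; then N,N′-ditosylhydrazine (2 eq), DBU (4 eq), THF, 0 °C
Reagents that add atoms: N,N′-ditosylhydrazine, Cc1ccc(cc1)S(=O)(=O)NNS(=O)(=O)c1ccc(C)cc1
Why: Acylation of the alcohol with the acyl bromide and then N-alkylation of N,N′-ditosylhydrazine by the bromoacetate with base-induced loss of two sulfinate ions (diazo formation by elimination) should give the diazoacetate, the 2-(trimethylsilyl)ethyl group being chosen because fluoride will later free the hindered acid without hydrolysis.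

Step 6
Reactants: 9 (2E)-6-methyl-2-{2-[4-(triisopropylsilyloxy)phenyl]ethyl}hepta-2,5-dienal; 13 2-(trimethylsilyl)ethyl diazoacetate
Product: 15 2-(trimethylsilyl)ethyl (4E)-2-diazo-8-methyl-3-oxo-4-{2-[4-(triisopropylsilyloxy)phenyl]ethyl}nona-4,7-dienoate, via diazo hydroxy ester 14 (not isolated)
Conditions: 13 (1.4 eq), DBU (0.15 eq), dry DMSO, rt; then 2-iodoxybenzoic acid (IBX, 2 eq), rt
Reagents that add atoms: none
Why: DBU-catalysed aldol-type addition of the nucleophilic diazo carbon to the aldehyde followed in the same flask by IBX oxidation of the allylic carbinol should give the acceptor-stabilised diazo keto ester, the carbinol stereocentre of racemic 14 being destroyed by the oxidation.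

Step 7
Reactants: 16 2-chloro-1,1-dimethoxyethane; 4 1-bromo-3-methylbut-2-ene (prenyl bromide)
Product: 18 1-methoxy-5-methylhex-4-en-1-yne, via sodium methoxyacetylide 17 (not isolated)
Conditions: NaNH2 (3.0 eq), liquid NH3, −33 °C; then 4 (0.9 eq), −33 °C; NH3 evaporated, pentane extraction, distillation at reduced pressure
Reagents that add atoms: none
Why: Sodium amide removes methanol and HCl from the chloroacetal and deprotonates the resulting methoxyacetylene, and the acetylide is then C-alkylated by the allylic bromide in an SN2 reaction (alkoxyacetylide alkylation) to a methyl ynol ether that cannot fragment thermally by a retro-ene path.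

Step 8
Reactants: 15 2-(trimethylsilyl)ethyl (4E)-2-diazo-8-methyl-3-oxo-4-{2-[4-(triisopropylsilyloxy)phenyl]ethyl}nona-4,7-dienoate; 18 1-methoxy-5-methylhex-4-en-1-yne
Product: 23 2-(trimethylsilyl)ethyl 4-hydroxy-6-methoxy-3,5-bis(3-methylbut-2-en-1-yl)-2-{2-[4-(triisopropylsilyloxy)phenyl]ethyl}benzoate, via vinylketene 19 (not isolated), via alkenylcyclobutenone 20 (not isolated), via dienylketene 21 (not isolated), via cyclohexadienone 22 (not isolated)
Conditions: 18 (2.5 eq), degassed ClCH2CH2Cl (0.05 M), hν (300 nm), rt until N2 evolution ends; then 80 °C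
Reagents that add atoms: none
Why: Proposed new method: irradiation expels N2 from 15 and Wolff rearrangement with migration of the alkenyl group (an ester alkoxy group migrates far less readily) should give the (alkoxycarbonyl)vinylketene 19, whose carbonyl carbon is attacked by the nucleophilic, prenyl-bearing carbon of ynol ether 18 in a regioselective [2+2] cycloaddition to the 4-alkenylcyclobutenone 20. At 80 °C 20 opens by reversible conrotatory 4π electrocyclic cleavage to dienylketene 21, and ring A is closed by thermal disrotatory 6π electrocyclisation of 21 (bond between the ketene carbon and the alkene CH); cyclohexadienone 22 then tautomerises irreversibly to phenol 23. The closest known reaction type is the Danheiser benzannulation of α-diazo ketones with alkoxy- or siloxyalkynes (photochemical Wolff variant); new is the ester on the diazo carbon, which should make the ketene more electrophilic toward the ynol ether. No stereocentre is formed. The selectivity needed is regiochemical and follows from the polarisation of both partners: the alkyne carbon bearing prenyl bonds to the ketene carbon (later C–OH), so this prenyl lies between OH and OMe, OMe ends meta to OH and the ester para. The (4E) alkene of 15 holds the prenyl C=C and its CH2 away from the carbene and ketene carbons (no intramolecular cyclopropanation, [2+2] addition or 1,5-hydrogen shift), and although either substituent of 20 may rotate inward, only the isomer of 21 with the alkenyl group cis to the ketene can cyclise and aromatisation drains the equilibrium.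

Step 9
Reactants: 23 2-(trimethylsilyl)ethyl 4-hydroxy-6-methoxy-3,5-bis(3-methylbut-2-en-1-yl)-2-{2-[4-(triisopropylsilyloxy)phenyl]ethyl}benzoate
Product: 24 4-hydroxy-2-[2-(4-hydroxyphenyl)ethyl]-6-methoxy-3,5-bis(3-methylbut-2-en-1-yl)benzoic acid (CNP0254933.0)
Conditions: TBAF (4 eq), THF, 0 °C to rt; cold aq. NH4Cl, then 0.5 M HCl to pH 4 at 0 °C
Reagents that add atoms: none
Why: Fluoride attacks silicon, not the hindered carbonyl, so the aryl silyl ether is cleaved and the 2-(trimethylsilyl)ethyl ester fragments by β-elimination to ethene, fluorotrimethylsilane and the carboxylate (fluoride-induced desilylative deprotection), while the prenyl groups and the aryl methyl ether are inert and the mild acidification avoids chroman formation.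

Compound list
1 | 4-(2-bromoethyl)phenol | Oc1ccc(CCBr)cc1 | starting material
2 | [4-(2-bromoethyl)phenoxy]tri(propan-2-yl)silane | CC(C)[Si](Oc1ccc(CCBr)cc1)(C(C)C)C(C)C | intermediate
3 | prop-2-yn-1-ol (propargyl alcohol) | C#CCO | starting material
4 | 1-bromo-3-methylbut-2-ene (prenyl bromide) | CC(C)=CCBr | starting material
5 | 6-methylhept-5-en-2-yn-1-ol | CC(C)=CCC#CCO | intermediate
6 | {2-[4-(triisopropylsilyloxy)phenyl]ethyl}magnesium bromide | Br[Mg]CCc1ccc(O[Si](C(C)C)(C(C)C)C(C)C)cc1 | intermediate (not isolated)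
7 | chelated alkenylmagnesium alkoxide, 3-(3-methylbut-2-en-1-yl)-4-{2-[4-(triisopropylsilyloxy)phenyl]ethyl}-2,5-dihydro-1,2-oxamagnesole | CC(C)=CCC1=C(CCc2ccc(O[Si](C(C)C)(C(C)C)C(C)C)cc2)CO[Mg]1 | intermediate (not isolated)
8 | (2E)-6-methyl-2-{2-[4-(triisopropylsilyloxy)phenyl]ethyl}hepta-2,5-dien-1-ol | OC/C(CCc1ccc(O[Si](C(C)C)(C(C)C)C(C)C)cc1)=C/CC=C(C)C | intermediate
9 | (2E)-6-methyl-2-{2-[4-(triisopropylsilyloxy)phenyl]ethyl}hepta-2,5-dienal | O=C/C(CCc1ccc(O[Si](C(C)C)(C(C)C)C(C)C)cc1)=C/CC=C(C)C | intermediate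
10 | 2-(trimethylsilyl)ethanol | C[Si](C)(C)CCO | starting material
11 | bromoacetyl bromide | BrCC(Br)=O | starting material
12 | 2-(trimethylsilyl)ethyl bromoacetate | C[Si](C)(C)CCOC(=O)CBr | intermediate (not isolated)
13 | 2-(trimethylsilyl)ethyl diazoacetate | C[Si](C)(C)CCOC(=O)C=[N+]=[N-] | intermediate
14 | 2-(trimethylsilyl)ethyl (4E)-2-diazo-3-hydroxy-8-methyl-4-{2-[4-(triisopropylsilyloxy)phenyl]ethyl}nona-4,7-dienoate (racemic) | C[Si](C)(C)CCOC(=O)C(=[N+]=[N-])C(O)/C(CCc1ccc(O[Si](C(C)C)(C(C)C)C(C)C)cc1)=C/CC=C(C)C | intermediate (not isolated)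
15 | 2-(trimethylsilyl)ethyl (4E)-2-diazo-8-methyl-3-oxo-4-{2-[4-(triisopropylsilyloxy)phenyl]ethyl}nona-4,7-dienoate | C[Si](C)(C)CCOC(=O)C(=[N+]=[N-])C(=O)/C(CCc1ccc(O[Si](C(C)C)(C(C)C)C(C)C)cc1)=C/CC=C(C)C | intermediate
16 | 2-chloro-1,1-dimethoxyethane | COC(CCl)OC | starting material
17 | sodium methoxyacetylide | [Na+].[C-]#COC | intermediate (not isolated)
18 | 1-methoxy-5-methylhex-4-en-1-yne | COC#CCC=C(C)C | intermediate
19 | vinylketene, 2-(trimethylsilyl)ethyl (3E)-7-methyl-2-(oxomethylidene)-3-{2-[4-(triisopropylsilyloxy)phenyl]ethyl}octa-3,6-dienoate | O=C=C(C(=O)OCC[Si](C)(C)C)/C(CCc1ccc(O[Si](C(C)C)(C(C)C)C(C)C)cc1)=C/CC=C(C)C | intermediate (not isolated)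
20 | 2-(trimethylsilyl)ethyl 2-methoxy-3-(3-methylbut-2-en-1-yl)-1-{(3E)-7-methyl-1-[4-(triisopropylsilyloxy)phenyl]octa-3,6-dien-3-yl}-4-oxocyclobut-2-ene-1-carboxylate (racemic) | COC1=C(CC=C(C)C)C(=O)C1(C(=O)OCC[Si](C)(C)C)/C(CCc1ccc(O[Si](C(C)C)(C(C)C)C(C)C)cc1)=C/CC=C(C)C | intermediate (not isolated)
21 | dienylketene, 2-(trimethylsilyl)ethyl 3-methoxy-4-(3-methylbut-2-en-1-yl)-2-{(3E)-7-methyl-1-[4-(triisopropylsilyloxy)phenyl]octa-3,6-dien-3-yl}-5-oxopenta-2,4-dienoate | COC(C(CC=C(C)C)=C=O)=C(C(=O)OCC[Si](C)(C)C)/C(CCc1ccc(O[Si](C(C)C)(C(C)C)C(C)C)cc1)=C/CC=C(C)C | intermediate (not isolated)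
22 | 2-(trimethylsilyl)ethyl 6-methoxy-3,5-bis(3-methylbut-2-en-1-yl)-4-oxo-2-{2-[4-(triisopropylsilyloxy)phenyl]ethyl}cyclohexa-1,5-diene-1-carboxylate (racemic) | COC1=C(CC=C(C)C)C(=O)C(CC=C(C)C)C(CCc2ccc(O[Si](C(C)C)(C(C)C)C(C)C)cc2)=C1C(=O)OCC[Si](C)(C)C | intermediate (not isolated)
23 | 2-(trimethylsilyl)ethyl 4-hydroxy-6-methoxy-3,5-bis(3-methylbut-2-en-1-yl)-2-{2-[4-(triisopropylsilyloxy)phenyl]ethyl}benzoate | COc1c(CC=C(C)C)c(O)c(CC=C(C)C)c(CCc2ccc(O[Si](C(C)C)(C(C)C)C(C)C)cc2)c1C(=O)OCC[Si](C)(C)C | intermediate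
24 | 4-hydroxy-2-[2-(4-hydroxyphenyl)ethyl]-6-methoxy-3,5-bis(3-methylbut-2-en-1-yl)benzoic acid (CNP0254933.0) | COc1c(CC=C(C)C)c(O)c(CC=C(C)C)c(CCc2ccc(O)cc2)c1C(=O)O | target

Total step count: 9. Longest linear sequence: 6 (steps 1, 3, 4, 6, 8, 9).

Steps most likely to fail

1. Step 8. The ynol ether may be captured by the ester carbonyl and ketene carbon in a hetero-[4+2] mode. Alternatively, light may isomerise the (4E) alkene before nitrogen loss, after which the ketene would add to its own prenyl alkene. The fallback uses known chemistry, sets out from 9 and returns at 24: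
   - Pinnick oxidation (NaClO2, NaH2PO4, 2-methylbut-2-ene, t-BuOH/water) would give (2E)-6-methyl-2-{2-[4-(triisopropylsilyloxy)phenyl]ethyl}hepta-2,5-dienoic acid F1.
   - Isobutyl chloroformate and Et3N would give the isobutyl carbonic mixed anhydride F2, which would acylate diazomethane to the α-diazo enone (3E)-1-diazo-7-methyl-3-{2-[4-(triisopropylsilyloxy)phenyl]ethyl}octa-3,6-dien-2-one F3. This is the substrate class on which the benzannulation is established.
   - Irradiation with 18 and heating as in step 8 would give 3-methoxy-2,6-bis(3-methylbut-2-en-1-yl)-5-{2-[4-(triisopropylsilyloxy)phenyl]ethyl}phenol F4, whose only free ring position is para to OH.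
   - Kolbe–Schmitt carboxylation of its potassium phenoxide (KOt-Bu, CO2 under pressure, about 140 °C) would give 4-hydroxy-6-methoxy-3,5-bis(3-methylbut-2-en-1-yl)-2-{2-[4-(triisopropylsilyloxy)phenyl]ethyl}benzoic acid F5.
   - TBAF as in step 9 would then give 24.

2. Step 3. Addition to the internal alkyne may be slow, the alkylcopper intermediate may lose β-hydride, or the anti selectivity may erode. The fallback sets out from 2 and returns at 8:
   - Alkylation of triethyl phosphonoacetate with 2 (NaH, DMF) would give ethyl 2-(diethoxyphosphoryl)-4-[4-(triisopropylsilyloxy)phenyl]butanoate F6.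
   - Horner–Wadsworth–Emmons olefination (LiCl, DBU, MeCN) with 4-methylpent-3-enal F7, freshly made from 4-methylpent-3-en-1-ol with Dess–Martin periodinane, would give ethyl (2E)-6-methyl-2-{2-[4-(triisopropylsilyloxy)phenyl]ethyl}hepta-2,5-dienoate F8 after removal of the (2Z) isomer.
   - DIBAL-H (CH2Cl2, −78 °C) would then give 8.

3. Step 6. DBU may move the skipped C5=C6 alkene of the enal into conjugation by γ-deprotonation, or the aldol equilibrium may lie on the side of the hindered aldehyde. The fallback sets out from 9 and returns at 15: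
   - Aldol addition of the lithium enolate of 2-(trimethylsilyl)ethyl acetate (LDA, THF, −78 °C) would give 2-(trimethylsilyl)ethyl (4E)-3-hydroxy-8-methyl-4-{2-[4-(triisopropylsilyloxy)phenyl]ethyl}nona-4,7-dienoate F9.
   - Dess–Martin oxidation would give the β-keto ester 2-(trimethylsilyl)ethyl (4E)-8-methyl-3-oxo-4-{2-[4-(triisopropylsilyloxy)phenyl]ethyl}nona-4,7-dienoate F10.
   - Regitz diazo transfer (4-acetamidobenzenesulfonyl azide, Et3N, MeCN) would then give 15.

Further compounds
F1 | step 8 | (2E)-6-methyl-2-{2-[4-(triisopropylsilyloxy)phenyl]ethyl}hepta-2,5-dienoic acid | OC(=O)/C(CCc1ccc(O[Si](C(C)C)(C(C)C)C(C)C)cc1)=C/CC=C(C)C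
F2 | step 8 | isobutyl carbonic mixed anhydride of F1 | CC(C)COC(=O)OC(=O)/C(CCc1ccc(O[Si](C(C)C)(C(C)C)C(C)C)cc1)=C/CC=C(C)C
F3 | step 8 | (3E)-1-diazo-7-methyl-3-{2-[4-(triisopropylsilyloxy)phenyl]ethyl}octa-3,6-dien-2-one | [N-]=[N+]=CC(=O)/C(CCc1ccc(O[Si](C(C)C)(C(C)C)C(C)C)cc1)=C/CC=C(C)C
F4 | step 8 | 3-methoxy-2,6-bis(3-methylbut-2-en-1-yl)-5-{2-[4-(triisopropylsilyloxy)phenyl]ethyl}phenol | COc1cc(CCc2ccc(O[Si](C(C)C)(C(C)C)C(C)C)cc2)c(CC=C(C)C)c(O)c1CC=C(C)C
F5 | step 8 | 4-hydroxy-6-methoxy-3,5-bis(3-methylbut-2-en-1-yl)-2-{2-[4-(triisopropylsilyloxy)phenyl]ethyl}benzoic acid | COc1c(CC=C(C)C)c(O)c(CC=C(C)C)c(CCc2ccc(O[Si](C(C)C)(C(C)C)C(C)C)cc2)c1C(=O)O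
F6 | step 3 | ethyl 2-(diethoxyphosphoryl)-4-[4-(triisopropylsilyloxy)phenyl]butanoate | CCOC(=O)C(CCc1ccc(O[Si](C(C)C)(C(C)C)C(C)C)cc1)P(=O)(OCC)OCC
F7 | step 3 | 4-methylpent-3-enal | CC(C)=CCC=O
F8 | step 3 | ethyl (2E)-6-methyl-2-{2-[4-(triisopropylsilyloxy)phenyl]ethyl}hepta-2,5-dienoate | CCOC(=O)/C(CCc1ccc(O[Si](C(C)C)(C(C)C)C(C)C)cc1)=C/CC=C(C)C
F9 | step 6 | 2-(trimethylsilyl)ethyl (4E)-3-hydroxy-8-methyl-4-{2-[4-(triisopropylsilyloxy)phenyl]ethyl}nona-4,7-dienoate | C[Si](C)(C)CCOC(=O)CC(O)/C(CCc1ccc(O[Si](C(C)C)(C(C)C)C(C)C)cc1)=C/CC=C(C)C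
F10 | step 6 | 2-(trimethylsilyl)ethyl (4E)-8-methyl-3-oxo-4-{2-[4-(triisopropylsilyloxy)phenyl]ethyl}nona-4,7-dienoate | C[Si](C)(C)CCOC(=O)CC(=O)/C(CCc1ccc(O[Si](C(C)C)(C(C)C)C(C)C)cc1)=C/CC=C(C)C
A1 | direct plan | allyl 5-[4-(tert-butyldimethylsilyloxy)phenyl]pent-2-ynoate | C=CCOC(=O)C#CCCc1ccc(O[Si](C)(C)C(C)(C)C)cc1
A2 | direct plan | 1-methoxy-3-(trimethylsilyloxy)cyclohexa-1,3-diene | COC1=CC(O[Si](C)(C)C)=CCC1
A3 | direct plan | allyl 2-{2-[4-(tert-butyldimethylsilyloxy)phenyl]ethyl}-4-hydroxy-6-methoxybenzoate | C=CCOC(=O)c1c(OC)cc(O)cc1CCc1ccc(O[Si](C)(C)C(C)(C)C)cc1
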